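## Retrosynthetic overview

1. Target 30 ⇐ desilylation and C9 ketone reduction ⇐ all-trans oxolane ketone 28 ⇐ Pd(0) formal [3+2] of vinyl epoxide 16 (O–C12′–C11′) with enone 26 (C10=C11); the oxolane is made last.
2. 16 ⇐ anti-chlorohydrin 15 ⇐ alkenylzinc from cyclopropyl alkyne 10 + (S)-α-chloroaldehyde 12; 26 ⇐ alkenylzinc from alkyne 22 + aldehyde 9, then oxidation.
3. 9 and 10 ⇐ alcohol 8 ⇐ key step: epoxide-triggered homoallyl → cyclopropylcarbinyl cation cascade of Z-epoxy ester 6, closing cyclopropane and δ-lactone in one operation (run once, it supplies four of the five rings).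
4. 6 ⇐ tert-butyl hex-5-ynoate 1 + (S)-epichlorohydrin 2; 22 ⇐ (3Z,6Z)-nona-3,6-dien-1-ol 17; 12 ⇐ (4Z,7Z)-deca-4,7-dienal 11.
5. Ring order: cyclopropane + δ-lactone together (step 3) → oxirane (step 8, consumed) → oxolane (step 15).

Assumption: 1, 11 and 17 are bought as catalogue compounds. Locants in the Why lines are those of the two C20 halves: C1/C1′ lactone C=O, C5 lactone CH–O, C6–C8 cyclopropane; the unprimed half carries 9-OH and 12-OH, the primed half the 9′E alkene; the oxolane is O–C11–C10–C11′–C12′.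

## Route

Step 1
Reactants: 1 tert-butyl hex-5-ynoate; 2 (S)-epichlorohydrin
Product: 5 tert-butyl 7-[(2S)-oxiran-2-yl]hept-5-ynoate, via lithium acetylide 3 (not isolated), via chlorohydrin 4 (not isolated)
Conditions: n-BuLi (1.0 equiv), THF, −78 °C; BF3·OEt2, then 2, −78 °C; then 2 M aq NaOH, 0 °C → rt
Reagents that add atoms: none
Why: Yamaguchi–Hirao alkynylation opens the oxirane of 2 only at its CH2 terminus and hydroxide then closes the chlorohydrin (intramolecular Williamson), so no bond to the stereocentre is made or broken and it stays S, while at −78 °C sp C–H lithiation outruns attack on the hindered tert-butyl ester.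

Step 2
Reactants: 5 tert-butyl 7-[(2S)-oxiran-2-yl]hept-5-ynoate
Product: 6 tert-butyl (5Z)-7-[(2S)-oxiran-2-yl]hept-5-enoate
Conditions: H2 (1 atm), Lindlar catalyst, quinoline, EtOAc, rt
Reagents that add atoms: none
Why: Lindlar semihydrogenation adds H2 syn to give the 5Z alkene that fixes the C5/C6 relationship in the cascade; oxirane and ester are inert.

Step 3
Reactants: 6 tert-butyl (5Z)-7-[(2S)-oxiran-2-yl]hept-5-enoate
Product: 8 (6R)-6-[(1S,2S)-2-(hydroxymethyl)cyclopropyl]oxan-2-one, via oxocarbenium trifluoroborate zwitterion 7 (not isolated)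
Conditions: BF3·OEt2 (0.3 equiv), CH2Cl2, −78 → −30 °C
Reagents that add atoms: none
Why: Proposed new method: the BF3-activated C8–O bond ionises with backside (homoallyl) participation of the C5=C6 π bond (3-exo closure, inversion at C8, trans ring because C9/O point away from the C4 side of the Z-alkene) and the developing cyclopropylcarbinyl cation at C5 is captured anti by the tert-butyl ester carbonyl, which then loses isobutene and returns the proton, so the single oxirane stereocentre plus the Z geometry set 5R,6S,8S; the closest known reaction types are homoallyl → cyclopropylcarbinyl sulfonate solvolysis and epoxide-initiated cation–olefin cyclisation terminated by a tert-butyl ester.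

Step 4
Reactants: 8 (6R)-6-[(1S,2S)-2-(hydroxymethyl)cyclopropyl]oxan-2-one
Product: 9 (1S,2S)-2-[(2R)-6-oxooxan-2-yl]cyclopropane-1-carbaldehyde
Conditions: Dess–Martin periodinane, NaHCO3, CH2Cl2, 0 °C → rt
Reagents that add atoms: none
Why: Dess–Martin oxidation of the primary alcohol under buffered conditions; the cyclopropyl α-centre does not epimerise and no new stereocentre is formed.

Step 5
Reactants: 9 (1S,2S)-2-[(2R)-6-oxooxan-2-yl]cyclopropane-1-carbaldehyde
Product: 10 (6R)-6-[(1S,2S)-2-ethynylcyclopropyl]oxan-2-one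
Conditions: (MeO)2P(O)CHN2, KOtBu, THF, −78 → −20 °C
Reagents that add atoms: dimethyl (diazomethyl)phosphonate, COP(=O)(OC)C=[N+]=[N-]
Why: Seyferth–Gilbert homologation (aprotic and cold, so the δ-lactone is not alcoholysed) converts CHO into C≡CH without touching any stereocentre.

Step 6
Reactants: 11 (4Z,7Z)-deca-4,7-dienal
Product: 12 (2S,4Z,7Z)-2-chlorodeca-4,7-dienal
Conditions: NCS, (2R,5R)-2,5-diphenylpyrrolidine (10 mol %), CH2Cl2, 0 °C → rt; pentane filtration, used at once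
Reagents that add atoms: N-chlorosuccinimide, ClN1C(=O)CCC1=O
Why: Organocatalytic enamine α-chlorination, with the C2-symmetric amine (antipode chosen for the 2S chloride) shielding one enamine face; this sets C12′ (it becomes 12′R after the inversion in step 8).

Step 7
Reactants: 10 (6R)-6-[(1S,2S)-2-ethynylcyclopropyl]oxan-2-one; 12 (2S,4Z,7Z)-2-chlorodeca-4,7-dienal
Product: 15 (6R)-6-[(1S,2R)-2-[(1E,3R,4S,6Z,9Z)-4-chloro-3-hydroxydodeca-1,6,9-trien-1-yl]cyclopropyl]oxan-2-one, via alkenylzirconocene chloride 13 (not isolated), via alkenyl(methyl)zinc 14 (not isolated)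
Conditions: Cp2Zr(H)Cl, CH2Cl2, rt; Me2Zn, −65 °C; then 12, 0 °C; aq NH4Cl
Reagents that add atoms: none
Why: Schwartz hydrozirconation (syn, Zr terminal) fixes the 9′E alkene, Zr→Zn transmetalation (Wipf) gives an ester-tolerant alkenylzinc, and its Cornforth/polar Felkin–Anh addition to the α-chloroaldehyde gives the 1,2-anti chlorohydrin (11′R,12′S).

Step 8
Reactants: 15 (6R)-6-[(1S,2R)-2-[(1E,3R,4S,6Z,9Z)-4-chloro-3-hydroxydodeca-1,6,9-trien-1-yl]cyclopropyl]oxan-2-one
Product: 16 (6R)-6-[(1S,2R)-2-{(E)-2-[(2R,3R)-3-[(2Z,5Z)-octa-2,5-dien-1-yl]oxiran-2-yl]ethenyl}cyclopropyl]oxan-2-one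
Conditions: Cs2CO3, MeCN, rt; filtered through basic alumina, used crude
Reagents that add atoms: none
Why: Intramolecular Williamson closure (SN2, inversion at C12′) turns the anti-chlorohydrin stereospecifically into the trans (11′R,12′R) vinyl epoxide under aprotic conditions that spare the lactone.

Step 9
Reactants: 17 (3Z,6Z)-nona-3,6-dien-1-ol
Product: 18 (3Z,6Z)-nona-3,6-dienal
Conditions: Dess–Martin periodinane, NaHCO3, CH2Cl2, 0 °C; used crude at once
Reagents that add atoms: none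
Why: Buffered Dess–Martin oxidation gives the β,γ-unsaturated aldehyde without migration of the 3Z alkene into conjugation.

Step 10
Reactants: 18 (3Z,6Z)-nona-3,6-dienal
Product: 20 rac-(5Z,8Z)-undeca-5,8-dien-1-yn-3-yl acetate, via bromomagnesium alkoxide 19 (not isolated)
Conditions: HC≡CMgBr, THF, −78 °C; then Ac2O, −78 °C → rt
Reagents that add atoms: ethynylmagnesium bromide, C#C[Mg]Br; acetic anhydride, CC(=O)OC(C)=O
Why: Grignard 1,2-addition at −78 °C (faster than enolisation of the skipped aldehyde) followed by in-flask O-acylation gives the racemic propargylic acetate for resolution.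

Step 11
Reactants: 20 rac-(5Z,8Z)-undeca-5,8-dien-1-yn-3-yl acetate
Product: 21 (3S,5Z,8Z)-undeca-5,8-dien-1-yn-3-ol
Conditions: Amano lipase PS, pH 7 phosphate buffer/acetone, 25 °C, to ca. 40 % conversion; unreacted (R)-acetate removed by chromatography
Reagents that add atoms: none
Why: Lipase kinetic resolution by enantioselective ester hydrolysis; by Kazlauskas' rule (ethynyl = medium, CH2CH=CH chain = large) the enzyme cleaves the ester whose carbinol is S by CIP (ethynyl outranks the alkyl chain), which sets C12.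

Step 12
Reactants: 21 (3S,5Z,8Z)-undeca-5,8-dien-1-yn-3-ol
Product: 22 tert-butyl(dimethyl){[(3S,5Z,8Z)-undeca-5,8-dien-1-yn-3-yl]oxy}silane
Conditions: TBSCl, imidazole, DMF, rt
Reagents that add atoms: tert-butyldimethylsilyl chloride, CC(C)(C)[Si](C)(C)Cl
Why: Silyl ether formation masks the C12 hydroxyl, so that only C9–OH is oxidised in step 14 and no free γ-OH interferes with the Pd step; the stereocentre is untouched.

Step 13
Reactants: 22 tert-butyl(dimethyl){[(3S,5Z,8Z)-undeca-5,8-dien-1-yn-3-yl]oxy}silane; 9 (1S,2S)-2-[(2R)-6-oxooxan-2-yl]cyclopropane-1-carbaldehyde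
Product: 25 (6R)-6-[(1S,2S)-2-[(2E,4S,6Z,9Z)-4-{[tert-butyl(dimethyl)silyl]oxy}-1-hydroxydodeca-2,6,9-trien-1-yl]cyclopropyl]oxan-2-one (both C1 epimers), via alkenylzirconocene chloride 23 (not isolated), via alkenyl(methyl)zinc 24 (not isolated)
Conditions: Cp2Zr(H)Cl (1.05 equiv), CH2Cl2, rt; Me2Zn, −65 °C; then 9, 0 °C; aq NH4Cl
Reagents that add atoms: none
Why: Hydrozirconation–transmetalation–aldehyde addition (Wipf) builds the C9–C10 bond and the 10E alkene in one flask without touching the lactone; the C9 epimer mixture is irrelevant because C9 is oxidised next.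

Step 14
Reactants: 25 (6R)-6-[(1S,2S)-2-[(2E,4S,6Z,9Z)-4-{[tert-butyl(dimethyl)silyl]oxy}-1-hydroxydodeca-2,6,9-trien-1-yl]cyclopropyl]oxan-2-one
Product: 26 (6R)-6-[(1S,2S)-2-[(2E,4S,6Z,9Z)-4-{[tert-butyl(dimethyl)silyl]oxy}dodeca-2,6,9-trienoyl]cyclopropyl]oxan-2-one
Conditions: Dess–Martin periodinane, NaHCO3, CH2Cl2, 0 °C → rt
Reagents that add atoms: none
Why: Dess–Martin oxidation of the allylic cyclopropyl carbinol converges both C9 epimers on the E-enone, the Michael acceptor for the annulation.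

Step 15
Reactants: 16 (6R)-6-[(1S,2R)-2-{(E)-2-[(2R,3R)-3-[(2Z,5Z)-octa-2,5-dien-1-yl]oxiran-2-yl]ethenyl}cyclopropyl]oxan-2-one; 26 (6R)-6-[(1S,2S)-2-[(2E,4S,6Z,9Z)-4-{[tert-butyl(dimethyl)silyl]oxy}dodeca-2,6,9-trienoyl]cyclopropyl]oxan-2-one
Product: 28 (6R)-6-[(1S,2S)-2-({(2S,3S,4S,5R)-2-[(1S,3Z,6Z)-1-{[tert-butyl(dimethyl)silyl]oxy}nona-3,6-dien-1-yl]-5-[(2Z,5Z)-octa-2,5-dien-1-yl]-4-[(E)-2-{(1R,2S)-2-[(2R)-6-oxooxan-2-yl]cyclopropyl}ethenyl]oxolan-3-yl}carbonyl)cyclopropyl]oxan-2-one, via π-allylpalladium alkoxide zwitterion 27 (not isolated)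
Conditions: Pd2(dba)3·CHCl3 (5 mol %), dppe (12 mol %), THF, 0 → 25 °C; 16 (1.3 equiv)
Reagents that add atoms: none
Why: Pd(0)-catalysed formal [3+2] cycloaddition of a vinyl epoxide with a Michael acceptor (Tsuji–Trost ionisation, oxa-Michael addition of the C12′ alkoxide to C11, then 5-ring C-allylation of the C10 enolate at C11′): C12′ is carried through untouched, C11′ is formed with net retention (Pd enters anti to C–O, the enolate attacks anti to Pd), and C10/C11 settle trans,trans because the oxa-Michael step is reversible and C10 is enolisable, giving the all-trans ring.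

Step 16
Reactants: 28 (the oxolane ketone of step 15)
Product: 29 (6R)-6-[(1S,2S)-2-[(R)-{(2S,3R,4S,5R)-2-[(1S,3Z,6Z)-1-{[tert-butyl(dimethyl)silyl]oxy}nona-3,6-dien-1-yl]-5-[(2Z,5Z)-octa-2,5-dien-1-yl]-4-[(E)-2-{(1R,2S)-2-[(2R)-6-oxooxan-2-yl]cyclopropyl}ethenyl]oxolan-3-yl}(hydroxy)methyl]cyclopropyl]oxan-2-one
Conditions: Me-CBS (30 mol %, enantiomer giving 9R), catecholborane, toluene, −78 °C; MeOH, then aq NaHCO3
Reagents that add atoms: none
Why: Corey–Bakshi–Shibata reduction: the doubly flanked oxolan-3-yl group is RL and cyclopropyl RS, so the catalyst of the required handedness gives the 9R carbinol, which is also the non-chelation polar Felkin–Anh/1,3-anti product; lactones and alkenes are untouched at −78 °C.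

Step 17
Reactants: 29 (the silyl-protected diol precursor of step 16)
Product: 30 (6R)-6-[(1S,2S)-2-[(R)-hydroxy{(2S,3R,4S,5R)-2-[(1S,3Z,6Z)-1-hydroxynona-3,6-dien-1-yl]-5-[(2Z,5Z)-octa-2,5-dien-1-yl]-4-[(E)-2-{(1R,2S)-2-[(2R)-6-oxooxan-2-yl]cyclopropyl}ethenyl]oxolan-3-yl}methyl]cyclopropyl]oxan-2-one (CNP0273074.1)
Conditions: HF·pyridine, pyridine, THF, 0 °C → rt
Reagents that add atoms: none
Why: Buffered fluoride-mediated Si–O cleavage frees the C12 hydroxyl without touching any stereocentre, the δ-lactones, the cyclopropyl carbinol or the skipped dienes.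

## Compound list

1 | tert-butyl hex-5-ynoate | C#CCCCC(=O)OC(C)(C)C | starting material
2 | (S)-epichlorohydrin, (2S)-2-(chloromethyl)oxirane | ClC[C@@H]1CO1 | starting material
3 | tert-butyl 6-lithiohex-5-ynoate (lithium acetylide of 1) | [Li]C#CCCCC(=O)OC(C)(C)C | intermediate
4 | tert-butyl (8S)-9-chloro-8-hydroxynon-5-ynoate | ClC[C@@H](O)CC#CCCCC(=O)OC(C)(C)C | intermediate
5 | tert-butyl 7-[(2S)-oxiran-2-yl]hept-5-ynoate | CC(C)(C)OC(=O)CCCC#CC[C@H]1CO1 | intermediate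
6 | tert-butyl (5Z)-7-[(2S)-oxiran-2-yl]hept-5-enoate | CC(C)(C)OC(=O)CCC/C=C\C[C@H]1CO1 | intermediate
7 | BF3-bound alkoxide/2-tert-butoxyoxan-1-ylium zwitterion with cyclopropane and ring already closed (5R,6S,8S) | F[B-](F)(F)OC[C@H]1C[C@@H]1[C@H]1CCCC(OC(C)(C)C)=[O+]1 | intermediate
8 | (6R)-6-[(1S,2S)-2-(hydroxymethyl)cyclopropyl]oxan-2-one | OC[C@H]1C[C@@H]1[C@H]1CCCC(=O)O1 | intermediate
9 | (1S,2S)-2-[(2R)-6-oxooxan-2-yl]cyclopropane-1-carbaldehyde | O=C[C@H]1C[C@@H]1[C@H]1CCCC(=O)O1 | intermediate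
10 | (6R)-6-[(1S,2S)-2-ethynylcyclopropyl]oxan-2-one | C#C[C@H]1C[C@@H]1[C@H]1CCCC(=O)O1 | intermediate
11 | (4Z,7Z)-deca-4,7-dienal | O=CCC/C=C\C/C=C\CC | starting material
12 | (2S,4Z,7Z)-2-chlorodeca-4,7-dienal | O=C[C@@H](Cl)C/C=C\C/C=C\CC | intermediate
13 | (E)-alkenylzirconocene chloride from 10 (Cp2ZrCl on the terminal alkene carbon; Cp drawn σ-bound) | Cl[Zr](C1C=CC=C1)(C1C=CC=C1)/C=C/[C@H]1C[C@@H]1[C@H]1CCCC(=O)O1 | intermediate
14 | (E)-alkenyl(methyl)zinc from 13 | C[Zn]/C=C/[C@H]1C[C@@H]1[C@H]1CCCC(=O)O1 | intermediate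
15 | (6R)-6-[(1S,2R)-2-[(1E,3R,4S,6Z,9Z)-4-chloro-3-hydroxydodeca-1,6,9-trien-1-yl]cyclopropyl]oxan-2-one | CC/C=C\C/C=C\C[C@H](Cl)[C@H](O)/C=C/[C@H]1C[C@@H]1[C@H]1CCCC(=O)O1 | intermediate
16 | (6R)-6-[(1S,2R)-2-{(E)-2-[(2R,3R)-3-[(2Z,5Z)-octa-2,5-dien-1-yl]oxiran-2-yl]ethenyl}cyclopropyl]oxan-2-one | CC/C=C\C/C=C\C[C@H]1O[C@@H]1/C=C/[C@H]1C[C@@H]1[C@H]1CCCC(=O)O1 | intermediate
17 | (3Z,6Z)-nona-3,6-dien-1-ol | OCC/C=C\C/C=C\CC | starting material
18 | (3Z,6Z)-nona-3,6-dienal | O=CC/C=C\C/C=C\CC | intermediate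
19 | bromomagnesium (5Z,8Z)-undeca-5,8-dien-1-yn-3-olate (racemic) | Br[Mg]OC(C#C)C/C=C\C/C=C\CC | intermediate
20 | rac-(5Z,8Z)-undeca-5,8-dien-1-yn-3-yl acetate | CC(=O)OC(C#C)C/C=C\C/C=C\CC | intermediate
21 | (3S,5Z,8Z)-undeca-5,8-dien-1-yn-3-ol | C#C[C@@H](O)C/C=C\C/C=C\CC | intermediate
22 | tert-butyl(dimethyl){[(3S,5Z,8Z)-undeca-5,8-dien-1-yn-3-yl]oxy}silane | C#C[C@@H](O[Si](C)(C)C(C)(C)C)C/C=C\C/C=C\CC | intermediate
23 | (E)-alkenylzirconocene chloride from 22 (Cp drawn σ-bound) | Cl[Zr](C1C=CC=C1)(C1C=CC=C1)/C=C/[C@@H](O[Si](C)(C)C(C)(C)C)C/C=C\C/C=C\CC | intermediate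
24 | (E)-alkenyl(methyl)zinc from 23 | C[Zn]/C=C/[C@@H](O[Si](C)(C)C(C)(C)C)C/C=C\C/C=C\CC | intermediate
25 | (6R)-6-[(1S,2S)-2-[(2E,4S,6Z,9Z)-4-{[tert-butyl(dimethyl)silyl]oxy}-1-hydroxydodeca-2,6,9-trien-1-yl]cyclopropyl]oxan-2-one, both C1 epimers | CC/C=C\C/C=C\C[C@H](O[Si](C)(C)C(C)(C)C)/C=C/C(O)[C@H]1C[C@@H]1[C@H]1CCCC(=O)O1 | intermediate
26 | (6R)-6-[(1S,2S)-2-[(2E,4S,6Z,9Z)-4-{[tert-butyl(dimethyl)silyl]oxy}dodeca-2,6,9-trienoyl]cyclopropyl]oxan-2-one | CC/C=C\C/C=C\C[C@H](O[Si](C)(C)C(C)(C)C)/C=C/C(=O)[C@H]1C[C@@H]1[C@H]1CCCC(=O)O1 | intermediate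
27 | π-allylpalladium alkoxide zwitterion from 16 (drawn as its η1 form at C11′, dppe on Pd not drawn) | CC/C=C\C/C=C\C[C@@H]([O-])[C@@H]([Pd+])/C=C/[C@H]1C[C@@H]1[C@H]1CCCC(=O)O1 | intermediate
28 | all-trans oxolane ketone (name in step 15; ring 2S,3S,4S,5R) | CC/C=C\C/C=C\C[C@H](O[Si](C)(C)C(C)(C)C)[C@H]1O[C@H](C/C=C\C/C=C\CC)[C@@H](/C=C/[C@H]2C[C@@H]2[C@H]2CCCC(=O)O2)[C@@H]1C(=O)[C@H]1C[C@@H]1[C@H]1CCCC(=O)O1 | intermediate
29 | 12-O-TBS ether of the target (name in step 16; C9 R, ring 2S,3R,4S,5R) | CC/C=C\C/C=C\C[C@H](O[Si](C)(C)C(C)(C)C)[C@H]1O[C@H](C/C=C\C/C=C\CC)[C@@H](/C=C/[C@H]2C[C@@H]2[C@H]2CCCC(=O)O2)[C@@H]1[C@H](O)[C@H]1C[C@@H]1[C@H]1CCCC(=O)O1 | intermediate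
30 | CNP0273074.1 (name in step 17) | CC/C=C\C/C=C\C[C@H](O)[C@H]1O[C@H](C/C=C\C/C=C\CC)[C@@H](/C=C/[C@H]2C[C@@H]2[C@H]2CCCC(=O)O2)[C@@H]1[C@H](O)[C@H]1C[C@@H]1[C@H]1CCCC(=O)O1 | target

## Step count and risks

Total steps: 17. Longest linear sequence: 10 (steps 1, 2, 3, 4, 5, 7, 8, 15, 16, 17); the other branch (steps 9–14, then 15–17) is 9.

Most likely to fail:

**Step 3 (cascade).** The BF3-activated terminal oxirane may divert into a Meinwald hydride shift or halohydrin formation, or close the cis-cyclopropane, instead of the 3-exo/lactonisation path. The fallback sets out from 4 (isolated by leaving out the NaOH stage of step 1) and comes back at 9. Lindlar semihydrogenation of 4 gives tert-butyl (5Z,8S)-9-chloro-8-hydroxynon-5-enoate F1. The trigger is then changed from Lewis-acid oxirane opening to sulfonate solvolysis: Tf2O and 2,6-di-tert-butyl-4-methylpyridine (CH2Cl2, −78 → 0 °C) turn the C8 hydroxyl into a triflate, which ionises with the same π-participation and ester capture (inversion at C8, isobutene lost) to give (6R)-6-[(1S,2S)-2-(chloromethyl)cyclopropyl]oxan-2-one F2. A sulfonate has no oxirane to rearrange and needs no Lewis acid. NaI followed by trimethylamine N-oxide in DMSO (Ganem oxidation) converts CH2Cl into CHO, which is 9.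

**Step 15 (Pd [3+2]).** A 1,3-disubstituted π-allyl and a singly activated acyclic enone are a demanding pair; the zwitterion may isomerise to a dienol or ketone, or erode at C11′, before the reversible oxa-Michael adduct closes. The fallback sets out from 9 and 22 (partner 16 unchanged) and comes back at 28. Zn(OTf)2/Et3N-mediated addition of alkyne 22 to 9 gives the propargylic alcohol (6R)-6-[(1S,2S)-2-[(4S,6Z,9Z)-4-{[tert-butyl(dimethyl)silyl]oxy}-1-hydroxydodeca-6,9-dien-2-yn-1-yl]cyclopropyl]oxan-2-one F3, and Dess–Martin oxidation gives the corresponding ynone F4. Ynones are much better oxa-Michael acceptors, so the Pd zwitterion from 16 should add and close by allenolate C-allylation to the 3-acyl-4-vinyl-4,5-dihydrofuran F5 (C11′ and C12′ as in 28). This vinylogous ester is reduced 1,4 at C10=C11 (Stryker's reagent or L-Selectride); C10 (enolisable) and C11 (reversible oxa-Michael) are then equilibrated to the all-trans ring with catalytic DBU, giving 28.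

**Step 16 (C9 reduction).** Cyclopropyl versus oxolanyl discrimination by the CBS catalyst, and the intrinsic facial bias of the ketone, are both unproven. The fallback sets out from 28 and comes back at 29. Reduce under chelation control instead (Zn(BH4)2, Et2O, −20 °C; zinc bridges the ketone and ring oxygens and hydride enters anti to C11′), which should give the C9 epimer of 29, the (9S)-alcohol F6. Mitsunobu inversion with chloroacetic acid (PPh3, DIAD, toluene) gives the (9R)-chloroacetate F7. Thiourea/NaHCO3 in EtOH removes the chloroacetyl group without touching the δ-lactones, giving 29.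

Further compounds

F1 | step 3 | tert-butyl (5Z,8S)-9-chloro-8-hydroxynon-5-enoate | ClC[C@@H](O)C/C=C\CCCC(=O)OC(C)(C)C
F2 | step 3 | (6R)-6-[(1S,2S)-2-(chloromethyl)cyclopropyl]oxan-2-one | ClC[C@H]1C[C@@H]1[C@H]1CCCC(=O)O1
F3 | step 15 | (6R)-6-[(1S,2S)-2-[(4S,6Z,9Z)-4-{[tert-butyl(dimethyl)silyl]oxy}-1-hydroxydodeca-6,9-dien-2-yn-1-yl]cyclopropyl]oxan-2-one (both C1 epimers) | CC/C=C\C/C=C\C[C@H](O[Si](C)(C)C(C)(C)C)C#CC(O)[C@H]1C[C@@H]1[C@H]1CCCC(=O)O1
F4 | step 15 | (6R)-6-[(1S,2S)-2-[(4S,6Z,9Z)-4-{[tert-butyl(dimethyl)silyl]oxy}dodeca-6,9-dien-2-ynoyl]cyclopropyl]oxan-2-one | CC/C=C\C/C=C\C[C@H](O[Si](C)(C)C(C)(C)C)C#CC(=O)[C@H]1C[C@@H]1[C@H]1CCCC(=O)O1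
F5 | step 15 | 4,5-dihydrofuran analogue of 28 with a C10=C11 double bond in the ring (C11′ and C12′ as in 28) | CC/C=C\C/C=C\C[C@H](O[Si](C)(C)C(C)(C)C)C1=C(C(=O)[C@H]2C[C@@H]2[C@H]2CCCC(=O)O2)[C@H](/C=C/[C@H]2C[C@@H]2[C@H]2CCCC(=O)O2)[C@@H](C/C=C\C/C=C\CC)O1
F6 | step 16 | C9 epimer of 29 (9S carbinol) | CC/C=C\C/C=C\C[C@H](O[Si](C)(C)C(C)(C)C)[C@H]1O[C@H](C/C=C\C/C=C\CC)[C@@H](/C=C/[C@H]2C[C@@H]2[C@H]2CCCC(=O)O2)[C@@H]1[C@@H](O)[C@H]1C[C@@H]1[C@H]1CCCC(=O)O1
F7 | step 16 | 9-O-chloroacetate of 29 (9R) | CC/C=C\C/C=C\C[C@H](O[Si](C)(C)C(C)(C)C)[C@H]1O[C@H](C/C=C\C/C=C\CC)[C@@H](/C=C/[C@H]2C[C@@H]2[C@H]2CCCC(=O)O2)[C@@H]1[C@H](OC(=O)CCl)[C@H]1C[C@@H]1[C@H]1CCCC(=O)O1
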